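The synthesis rests on cutting the C9–C10 bond of seven-membered ring B. The target's contiguous array, C10 carbinol, C9 carbinol and C8 carrying exocyclic C14, is what remains when C9, the oxygen-bearing terminus of a 2-substituted allylstannane with tin on C14, adds to a C10 aldehyde. A single Lewis-acid-promoted allyl transfer thus closes ring B onto ring A, forms C9–C10, sets C9 and C10 and leaves the C8=C14 methylene for a hydroxyl-directed epoxidation. The precursor is an enantioenriched cyclopentane (ring A) bearing the C10 aldehyde on quaternary C1, a C4 methoxymethyl ether, and on C5 the side chain with the C6 isovalerate and the (Z)-γ-(methoxymethoxy)allylstannane.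

Key step: step 17

Remark: atom labels follow the daucane skeleton (ring A: C1–C5; ring B: C5, C6, C7, C8, C9, C10, C1; C14 on C8, C15 on C1); α is the face of H5 and β that of C15. The ligand enantiomer in step 3 is assumed to be the one that delivers the 1S quaternary centre.

Step 1
Reactants: 1 3-ethoxycyclopent-2-en-1-one
Product: 4 3-(hydroxymethyl)cyclopent-2-en-1-one, via the lithium alkoxide adduct 2 (not isolated), via the enone methoxymethyl ether 3 (not isolated)
Conditions: Bu3SnCH2OCH2OMe, n-BuLi, THF, −78 °C; then 1, −78 to 0 °C; then 3 M HCl, THF, 45 °C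
Reagents that add atoms: tributyl[(methoxymethoxy)methyl]stannane COCOC[Sn](CCCC)(CCCC)CCCC; water O
Why: Stork–Danheiser sequence in which the alkoxymethyllithium from tin–lithium exchange adds 1,2 to the vinylogous ester and aqueous acid then unmasks the transposed enone and cleaves the methoxymethyl acetal in the same pot; no stereocentre is formed.

Step 2
Reactants: 4 3-(hydroxymethyl)cyclopent-2-en-1-one
Product: 5 3-({[tert-butyl(dimethyl)silyl]oxy}methyl)cyclopent-2-en-1-one
Conditions: TBSCl, imidazole, CH2Cl2, 0 °C to rt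
Reagents that add atoms: tert-butyldimethylsilyl chloride CC(C)(C)[Si](C)(C)Cl
Why: Standard silyl ether formation on a primary alcohol, giving a fluoride-labile mask for C10 that should survive every step up to step 15.

Step 3
Reactants: 5 3-({[tert-butyl(dimethyl)silyl]oxy}methyl)cyclopent-2-en-1-one
Product: 7 tert-butyl(dimethyl){[(1S)-1-methyl-3-(trimethylsilyloxy)cyclopent-2-en-1-yl]methoxy}silane, via the dimethylaluminium enolate 6 (not isolated)
Conditions: Me3Al, Cu(O2CC4H3S) (copper thiophene-2-carboxylate, 5 mol %), chiral biaryl phosphoramidite ligand (10 mol %), Et2O, −30 °C; then TMSOTf, −30 °C to rt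
Reagents that add atoms: trimethylaluminium C[Al](C)C; trimethylsilyl trifluoromethanesulfonate C[Si](C)(C)OS(=O)(=O)C(F)(F)F
Why: Copper-catalysed asymmetric conjugate addition of trimethylaluminium to a 3-substituted cyclopentenone should set quaternary C1 (S) under ligand control, and silylation of the aluminium enolate fixes the enolate regiochemistry at C4–C5.

Step 4
Reactants: 7 tert-butyl(dimethyl){[(1S)-1-methyl-3-(trimethylsilyloxy)cyclopent-2-en-1-yl]methoxy}silane
Product: 8 (2S,3S)-2-[(benzyloxy)methyl]-3-({[tert-butyl(dimethyl)silyl]oxy}methyl)-3-methylcyclopentan-1-one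
Conditions: BnOCH2Cl, ZnBr2 (10 mol %), CH2Cl2, −20 to 0 °C
Reagents that add atoms: benzyl chloromethyl ether ClCOCc1ccccc1
Why: Mukaiyama-type Lewis-acid alkylation of the silyl enol ether by the benzyloxymethyl cation; C5 should form by attack anti to the bulkier silyloxymethyl arm on C1, placing the new C6 arm cis to the C15 methyl, which is also the arrangement favoured at equilibrium for this epimerisable centre.

Step 5
Reactants: 8 (2S,3S)-2-[(benzyloxy)methyl]-3-({[tert-butyl(dimethyl)silyl]oxy}methyl)-3-methylcyclopentan-1-one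
Product: 9 (1R,2S,3S)-2-[(benzyloxy)methyl]-3-({[tert-butyl(dimethyl)silyl]oxy}methyl)-3-methyl-1-(propan-2-yl)cyclopentan-1-ol
Conditions: iPrMgCl, anhydrous CeCl3, THF, −78 to 0 °C
Reagents that add atoms: isopropylmagnesium chloride CC(C)[Mg]Cl
Why: Organocerium 1,2-addition, which suppresses enolisation and reduction of the hindered ketone; isopropyl should enter from the α-face, anti to the adjacent C5 arm, setting C4 (R) with its hydroxyl cis to that arm.

Step 6
Reactants: 9 (1R,2S,3S)-2-[(benzyloxy)methyl]-3-({[tert-butyl(dimethyl)silyl]oxy}methyl)-3-methyl-1-(propan-2-yl)cyclopentan-1-ol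
Product: 10 {[(1S,2S,3R)-2-[(benzyloxy)methyl]-3-(methoxymethoxy)-1-methyl-3-(propan-2-yl)cyclopentyl]methoxy}(tert-butyl)dimethylsilane
Conditions: MOMCl, iPr2NEt, Bu4NI (cat.), ClCH2CH2Cl, 60 °C
Reagents that add atoms: chloromethyl methyl ether COCCl
Why: Methoxymethyl acetal formation on the tertiary alcohol under forcing, non-acidic conditions; this ether is the chelating handle for step 12 and leaves together with the C9 acetal in step 18.

Step 7
Reactants: 10 {[(1S,2S,3R)-2-[(benzyloxy)methyl]-3-(methoxymethoxy)-1-methyl-3-(propan-2-yl)cyclopentyl]methoxy}(tert-butyl)dimethylsilane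
Product: 11 [(1S,2S,5R)-2-({[tert-butyl(dimethyl)silyl]oxy}methyl)-5-(methoxymethoxy)-2-methyl-5-(propan-2-yl)cyclopentyl]methanol
Conditions: H2 (1 atm), Pd/C, EtOAc, rt
Reagents that add atoms: none
Why: Hydrogenolysis of the benzyl ether, to which the silyl ether and the acetal are inert and which meets no alkene at this stage.

Step 8
Reactants: 11 [(1S,2S,5R)-2-({[tert-butyl(dimethyl)silyl]oxy}methyl)-5-(methoxymethoxy)-2-methyl-5-(propan-2-yl)cyclopentyl]methanol
Product: 12 (1R,2S,5R)-2-({[tert-butyl(dimethyl)silyl]oxy}methyl)-5-(methoxymethoxy)-2-methyl-5-(propan-2-yl)cyclopentane-1-carbaldehyde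
Conditions: Dess–Martin periodinane, NaHCO3, CH2Cl2, 0 °C to rt
Reagents that add atoms: none
Why: Buffered Dess–Martin oxidation should give the aldehyde without β-elimination, and the epimerisable C5 already holds its more stable configuration (formyl trans to isopropyl).

Step 9
Reactants: 13 2-methylidenepropane-1,3-diol
Product: 14 2-[(methoxymethoxy)methyl]prop-2-en-1-ol
Conditions: NaH (1.0 equiv), THF, 0 °C; MOMCl (1.0 equiv)
Reagents that add atoms: chloromethyl methyl ether COCCl
Why: Williamson-type monoalkylation of the symmetrical diol with one equivalent of base and chloromethyl methyl ether; the mono-ether is separable from diol and bis-ether.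

Step 10
Reactants: 14 2-[(methoxymethoxy)methyl]prop-2-en-1-ol
Product: 15 3-bromo-2-[(methoxymethoxy)methyl]prop-1-ene
Conditions: CBr4, PPh3, CH2Cl2, 0 °C
Reagents that add atoms: carbon tetrabromide BrC(Br)(Br)Br
Why: Appel reaction converts the primary allylic alcohol into the bromide under neutral conditions that leave the acetal intact.

Step 11
Reactants: 15 3-bromo-2-[(methoxymethoxy)methyl]prop-1-ene
Product: 16 tributyl{2-[(methoxymethoxy)methyl]prop-2-en-1-yl}stannane
Conditions: Bu3SnLi (from Bu3SnH and LiN(iPr)2), THF, −78 °C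
Reagents that add atoms: tributylstannane CCCC[SnH](CCCC)CCCC
Why: Nucleophilic substitution of the allylic bromide by tributylstannyllithium; direct and allylically transposed attack give the same product because the allyl unit is symmetrical.

Step 12
Reactants: 12 (1R,2S,5R)-2-({[tert-butyl(dimethyl)silyl]oxy}methyl)-5-(methoxymethoxy)-2-methyl-5-(propan-2-yl)cyclopentane-1-carbaldehyde; 16 tributyl{2-[(methoxymethoxy)methyl]prop-2-en-1-yl}stannane
Product: 17 (1S)-1-[(1S,2S,5R)-2-({[tert-butyl(dimethyl)silyl]oxy}methyl)-5-(methoxymethoxy)-2-methyl-5-(propan-2-yl)cyclopentyl]-3-[(methoxymethoxy)methyl]but-3-en-1-ol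
Conditions: MgBr2·OEt2 (3 equiv), CH2Cl2, −20 °C to rt
Reagents that add atoms: none
Why: Chelation-controlled Lewis-acid allylstannane addition (SE2′) in which MgBr2 ties the aldehyde oxygen to the C4 acetal oxygen in a six-membered chelate on the β-face of ring A, so that the allyl group should attack the carbonyl face turned away from the C15 methyl and set C6 as S.

Step 13
Reactants: 17 (1S)-1-[(1S,2S,5R)-2-({[tert-butyl(dimethyl)silyl]oxy}methyl)-5-(methoxymethoxy)-2-methyl-5-(propan-2-yl)cyclopentyl]-3-[(methoxymethoxy)methyl]but-3-en-1-ol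
Product: 19 (1S,3Z)-1-[(1S,2S,5R)-2-({[tert-butyl(dimethyl)silyl]oxy}methyl)-5-(methoxymethoxy)-2-methyl-5-(propan-2-yl)cyclopentyl]-4-(methoxymethoxy)-3-[(tributylstannyl)methyl]but-3-en-1-ol, via the dilithio alkoxide allyl anion 18 (not isolated)
Conditions: sec-BuLi (2.2 equiv), THF, −78 °C; Bu3SnCl (1.1 equiv), −78 °C; then H2O
Reagents that add atoms: tributyltin chloride CCCC[Sn](Cl)(CCCC)CCCC
Why: Directed α-lithiation of the allylic methoxymethyl ether (the first equivalent of base is consumed by the hydroxyl) gives the lithium-chelated (Z)-alkoxyallyl anion, which tributyltin chloride should capture at the unhindered γ-terminus C14 to give the (Z)-γ-alkoxyallylstannane.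

Step 14
Reactants: 19 (1S,3Z)-1-[(1S,2S,5R)-2-({[tert-butyl(dimethyl)silyl]oxy}methyl)-5-(methoxymethoxy)-2-methyl-5-(propan-2-yl)cyclopentyl]-4-(methoxymethoxy)-3-[(tributylstannyl)methyl]but-3-en-1-ol
Product: 20 (1S,3Z)-1-[(1S,2S,5R)-2-({[tert-butyl(dimethyl)silyl]oxy}methyl)-5-(methoxymethoxy)-2-methyl-5-(propan-2-yl)cyclopentyl]-4-(methoxymethoxy)-3-[(tributylstannyl)methyl]but-3-en-1-yl 3-methylbutanoate
Conditions: (iBuCO)2O, DMAP, Et3N, CH2Cl2, rt
Reagents that add atoms: 3-methylbutanoic anhydride CC(C)CC(=O)OC(=O)CC(C)C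
Why: DMAP-catalysed acylation of the only free hydroxyl under basic conditions that leave the acid-sensitive enol ether and allylstannane untouched.

Step 15
Reactants: 20 (1S,3Z)-1-[(1S,2S,5R)-2-({[tert-butyl(dimethyl)silyl]oxy}methyl)-5-(methoxymethoxy)-2-methyl-5-(propan-2-yl)cyclopentyl]-4-(methoxymethoxy)-3-[(tributylstannyl)methyl]but-3-en-1-yl 3-methylbutanoate
Product: 21 (1S,3Z)-1-[(1S,2S,5R)-2-(hydroxymethyl)-5-(methoxymethoxy)-2-methyl-5-(propan-2-yl)cyclopentyl]-4-(methoxymethoxy)-3-[(tributylstannyl)methyl]but-3-en-1-yl 3-methylbutanoate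
Conditions: Bu4NF, THF, 0 °C to rt
Reagents that add atoms: none
Why: Fluoride-mediated desilylation of the primary silyl ether; allylstannane, enol ether, ester and acetals are inert to fluoride.

Step 16
Reactants: 21 (1S,3Z)-1-[(1S,2S,5R)-2-(hydroxymethyl)-5-(methoxymethoxy)-2-methyl-5-(propan-2-yl)cyclopentyl]-4-(methoxymethoxy)-3-[(tributylstannyl)methyl]but-3-en-1-yl 3-methylbutanoate
Product: 22 (1S,3Z)-1-[(1S,2S,5R)-2-formyl-5-(methoxymethoxy)-2-methyl-5-(propan-2-yl)cyclopentyl]-4-(methoxymethoxy)-3-[(tributylstannyl)methyl]but-3-en-1-yl 3-methylbutanoate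
Conditions: SO3·pyridine, DMSO, iPr2NEt, CH2Cl2, 0 °C
Reagents that add atoms: none
Why: Parikh–Doering oxidation, a non-acidic activated-DMSO oxidation compatible with γ-alkoxyallylstannanes, should give the non-enolisable neopentyl aldehyde.

Step 17
Reactants: 22 (1S,3Z)-1-[(1S,2S,5R)-2-formyl-5-(methoxymethoxy)-2-methyl-5-(propan-2-yl)cyclopentyl]-4-(methoxymethoxy)-3-[(tributylstannyl)methyl]but-3-en-1-yl 3-methylbutanoate
Product: 23 (1S,4R,5S,6S,9R,10S)-10α-hydroxy-4β,9α-bis(methoxymethoxy)dauc-8(14)-en-6α-yl 3-methylbutanoate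
Conditions: BF3·OEt2 (2.5 equiv), CH2Cl2, −78 °C; then aq. NaHCO3
Reagents that add atoms: none
Why: BF3 binds the C10 aldehyde oxygen and the enol ether carbon C9, the γ-terminus of the allylstannane, attacks C10 in an SE2′ process in which the C14–Sn bond, aligned with the π system, is lost as Bu3SnF and the C8=C14 methylene remains. The closest known reaction type is the Lewis-acid-promoted intramolecular addition of γ-alkoxyallylstannanes to aldehydes used to close oxygen heterocycles and carbocycles. Ring B closes in a 7-exo-trig mode with respect to the carbonyl, the allyl unit being tethered through its central carbon C8 so that C8 and C9 enter the ring and C14 stays exocyclic, and the trans relation of the two arms on ring A gives the trans-fused hydroazulene. C10 should be set by the aldehyde rotamer in which the BF3-bound oxygen lies anti to the axial C15 methyl on C1, which leads to the 10α-alcohol. C9 should be set by the (Z)-enol ether geometry, which places the methoxymethoxy group pseudo-equatorial, together with the synclinal alignment of C8=C9 and C10=O generally preferred in intramolecular allylstannane additions, which gives the 9α-ether cis to the 10α-hydroxyl. The step needs γ-selectivity, secured by tin on C14 and the donor oxygen on C9 (α-attack would demand a nine-membered ring), and tolerance of the ester and acetals, which BF3·OEt2 at −78 °C should provide.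

Step 18
Reactants: 23 (1S,4R,5S,6S,9R,10S)-10α-hydroxy-4β,9α-bis(methoxymethoxy)dauc-8(14)-en-6α-yl 3-methylbutanoate
Product: 24 (1S,4R,5S,6S,9R,10S)-4β,9α,10α-trihydroxydauc-8(14)-en-6α-yl 3-methylbutanoate
Conditions: ZnBr2, n-PrSH, CH2Cl2, 0 °C to rt
Reagents that add atoms: none
Why: Zinc-assisted thiolysis of both formaldehyde acetals, in which the thiol traps the methoxymethyl fragment so that the ester, the allylic alcohol and the tertiary carbinol are not exposed to protic acid.

Step 19
Reactants: 24 (1S,4R,5S,6S,9R,10S)-4β,9α,10α-trihydroxydauc-8(14)-en-6α-yl 3-methylbutanoate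
Product: 25 (1S,4R,5S,6S,8S,9S,10S)-8α,14-epoxy-4β,9α,10α-trihydroxydaucan-6α-yl 3-methylbutanoate (CNP0307265.1)
Conditions: VO(acac)2 (5 mol %), t-BuOOH, CH2Cl2, 0 °C to rt
Reagents that add atoms: tert-butyl hydroperoxide CC(C)(C)OO
Why: Vanadium-catalysed hydroxyl-directed epoxidation in which the allylic 9α-hydroxyl, supported by the 10α-hydroxyl, binds the metal peroxide and should deliver oxygen to the α-face of the only alkene, setting C8 as S.

Compound list
1 | 3-ethoxycyclopent-2-en-1-one | CCOC1=CC(=O)CC1 | starting material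
2 | lithium 3-ethoxy-1-[(methoxymethoxy)methyl]cyclopent-2-en-1-olate | CCOC1=CC([O-])(COCOC)CC1.[Li+] | intermediate (not isolated)
3 | 3-[(methoxymethoxy)methyl]cyclopent-2-en-1-one | COCOCC1=CC(=O)CC1 | intermediate (not isolated)
4 | 3-(hydroxymethyl)cyclopent-2-en-1-one | OCC1=CC(=O)CC1 | intermediate
5 | 3-({[tert-butyl(dimethyl)silyl]oxy}methyl)cyclopent-2-en-1-one | CC(C)(C)[Si](C)(C)OCC1=CC(=O)CC1 | intermediate
6 | dimethylaluminium (3S)-3-({[tert-butyl(dimethyl)silyl]oxy}methyl)-3-methylcyclopent-1-en-1-olate | CC(C)(C)[Si](C)(C)OC[C@@]1(C)CCC(O[Al](C)C)=C1 | intermediate (not isolated)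
7 | tert-butyl(dimethyl){[(1S)-1-methyl-3-(trimethylsilyloxy)cyclopent-2-en-1-yl]methoxy}silane | CC(C)(C)[Si](C)(C)OC[C@@]1(C)CCC(O[Si](C)(C)C)=C1 | intermediate
8 | (2S,3S)-2-[(benzyloxy)methyl]-3-({[tert-butyl(dimethyl)silyl]oxy}methyl)-3-methylcyclopentan-1-one | CC(C)(C)[Si](C)(C)OC[C@@]1(C)CCC(=O)[C@@H]1COCc1ccccc1 | intermediate
9 | (1R,2S,3S)-2-[(benzyloxy)methyl]-3-({[tert-butyl(dimethyl)silyl]oxy}methyl)-3-methyl-1-(propan-2-yl)cyclopentan-1-ol | CC(C)(C)[Si](C)(C)OC[C@@]1(C)CC[C@@](O)(C(C)C)[C@@H]1COCc1ccccc1 | intermediate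
10 | {[(1S,2S,3R)-2-[(benzyloxy)methyl]-3-(methoxymethoxy)-1-methyl-3-(propan-2-yl)cyclopentyl]methoxy}(tert-butyl)dimethylsilane | CC(C)(C)[Si](C)(C)OC[C@@]1(C)CC[C@@](OCOC)(C(C)C)[C@@H]1COCc1ccccc1 | intermediate
11 | [(1S,2S,5R)-2-({[tert-butyl(dimethyl)silyl]oxy}methyl)-5-(methoxymethoxy)-2-methyl-5-(propan-2-yl)cyclopentyl]methanol | CC(C)(C)[Si](C)(C)OC[C@@]1(C)CC[C@@](OCOC)(C(C)C)[C@@H]1CO | intermediate
12 | (1R,2S,5R)-2-({[tert-butyl(dimethyl)silyl]oxy}methyl)-5-(methoxymethoxy)-2-methyl-5-(propan-2-yl)cyclopentane-1-carbaldehyde | CC(C)(C)[Si](C)(C)OC[C@@]1(C)CC[C@@](OCOC)(C(C)C)[C@@H]1C=O | intermediate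
13 | 2-methylidenepropane-1,3-diol | C=C(CO)CO | starting material
14 | 2-[(methoxymethoxy)methyl]prop-2-en-1-ol | C=C(CO)COCOC | intermediate
15 | 3-bromo-2-[(methoxymethoxy)methyl]prop-1-ene | C=C(CBr)COCOC | intermediate
16 | tributyl{2-[(methoxymethoxy)methyl]prop-2-en-1-yl}stannane | C=C(COCOC)C[Sn](CCCC)(CCCC)CCCC | intermediate
17 | (1S)-1-[(1S,2S,5R)-2-({[tert-butyl(dimethyl)silyl]oxy}methyl)-5-(methoxymethoxy)-2-methyl-5-(propan-2-yl)cyclopentyl]-3-[(methoxymethoxy)methyl]but-3-en-1-ol | CC(C)(C)[Si](C)(C)OC[C@@]1(C)CC[C@@](OCOC)(C(C)C)[C@@H]1[C@@H](O)CC(=C)COCOC | intermediate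
18 | dilithio derivative of 17 (C6 lithium alkoxide, C9 α-(methoxymethoxy)allyllithium) | CC(C)(C)[Si](C)(C)OC[C@@]1(C)CC[C@@](OCOC)(C(C)C)[C@@H]1[C@@H](O[Li])CC(=C)C([Li])OCOC | intermediate (not isolated)
19 | (1S,3Z)-1-[(1S,2S,5R)-2-({[tert-butyl(dimethyl)silyl]oxy}methyl)-5-(methoxymethoxy)-2-methyl-5-(propan-2-yl)cyclopentyl]-4-(methoxymethoxy)-3-[(tributylstannyl)methyl]but-3-en-1-ol | CC(C)(C)[Si](C)(C)OC[C@@]1(C)CC[C@@](OCOC)(C(C)C)[C@@H]1[C@@H](O)C/C(C[Sn](CCCC)(CCCC)CCCC)=C/OCOC | intermediate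
20 | (1S,3Z)-1-[(1S,2S,5R)-2-({[tert-butyl(dimethyl)silyl]oxy}methyl)-5-(methoxymethoxy)-2-methyl-5-(propan-2-yl)cyclopentyl]-4-(methoxymethoxy)-3-[(tributylstannyl)methyl]but-3-en-1-yl 3-methylbutanoate | CC(C)(C)[Si](C)(C)OC[C@@]1(C)CC[C@@](OCOC)(C(C)C)[C@@H]1[C@@H](OC(=O)CC(C)C)C/C(C[Sn](CCCC)(CCCC)CCCC)=C/OCOC | intermediate
21 | (1S,3Z)-1-[(1S,2S,5R)-2-(hydroxymethyl)-5-(methoxymethoxy)-2-methyl-5-(propan-2-yl)cyclopentyl]-4-(methoxymethoxy)-3-[(tributylstannyl)methyl]but-3-en-1-yl 3-methylbutanoate | OC[C@@]1(C)CC[C@@](OCOC)(C(C)C)[C@@H]1[C@@H](OC(=O)CC(C)C)C/C(C[Sn](CCCC)(CCCC)CCCC)=C/OCOC | intermediate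
22 | (1S,3Z)-1-[(1S,2S,5R)-2-formyl-5-(methoxymethoxy)-2-methyl-5-(propan-2-yl)cyclopentyl]-4-(methoxymethoxy)-3-[(tributylstannyl)methyl]but-3-en-1-yl 3-methylbutanoate | O=C[C@@]1(C)CC[C@@](OCOC)(C(C)C)[C@@H]1[C@@H](OC(=O)CC(C)C)C/C(C[Sn](CCCC)(CCCC)CCCC)=C/OCOC | intermediate
23 | (1S,4R,5S,6S,9R,10S)-10α-hydroxy-4β,9α-bis(methoxymethoxy)dauc-8(14)-en-6α-yl 3-methylbutanoate | CC(C)CC(=O)O[C@H]1CC(=C)[C@@H](OCOC)[C@@H](O)[C@@]2(C)CC[C@@](OCOC)(C(C)C)[C@H]12 | intermediate
24 | (1S,4R,5S,6S,9R,10S)-4β,9α,10α-trihydroxydauc-8(14)-en-6α-yl 3-methylbutanoate | CC(C)CC(=O)O[C@H]1CC(=C)[C@@H](O)[C@@H](O)[C@@]2(C)CC[C@@](O)(C(C)C)[C@H]12 | intermediate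
25 | (1S,4R,5S,6S,8S,9S,10S)-8α,14-epoxy-4β,9α,10α-trihydroxydaucan-6α-yl 3-methylbutanoate (CNP0307265.1) | CC(C)CC(=O)O[C@H]1C[C@]2(CO2)[C@@H](O)[C@@H](O)[C@@]2(C)CC[C@@](O)(C(C)C)[C@H]12 | target

Total step count: 19. Longest linear sequence: 16 steps (steps 1–8 and 12–19, from 3-ethoxycyclopent-2-en-1-one); steps 9–11 make the allylstannane 16.

The three steps most likely to fail:

Step 17. The allyl transfer may proceed through the other ring twist with the antiperiplanar instead of the synclinal alignment, so that the enol ether reacts on its wrong face and C9 forms with the 9β configuration. The fallback sets out from 22 and corrects C9 by oxidation and reduction. The same cyclisation would then give the 9-epimeric ether F1. Thiolytic removal of both acetals (ZnBr2, n-PrSH, CH2Cl2) would give the 9β-triol F2. MnO2 in CH2Cl2 should oxidise only the allylic C9 hydroxyl, to the 9-ketone F3. Luche reduction (NaBH4, CeCl3·7H2O, MeOH, −78 °C) should add hydride from the β-face, anti to the axial 10α-hydroxyl, and returns the route at 24.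

Step 13. The lithium alkoxide at C6 may aggregate with the base or divert it to the C7 allylic position, giving incomplete or non-regioselective metalation and stannylation. The fallback masks the hydroxyl before metalation. Setting out from 17, TMSCl and imidazole in CH2Cl2 give the trimethylsilyl ether F4. One equivalent of sec-BuLi (THF, −78 °C) gives the monolithio species F5, which Bu3SnCl converts into the stannane silyl ether F6. Methanolysis of the trimethylsilyl ether (K2CO3, MeOH, 0 °C), which leaves the tert-butyldimethylsilyl ether and the allylstannane intact, returns the route at 19.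

Step 4. The methyl and silyloxymethyl groups on C1 may discriminate poorly between the two faces of the enol ether, so that C5 (and through it C4 in step 5) forms with low facial selectivity. The fallback replaces substrate control by catalyst control. Setting out from 7, hydroxymethylation with aqueous formaldehyde under Sc(OTf)3 catalysis with a chiral 2,2′-bipyridine diol ligand matched to the substrate gives the hydroxymethyl ketone F7. Benzylation under neutral conditions (2-benzyloxy-1-methylpyridinium trifluoromethanesulfonate, MgO, PhCF3, 85 °C), which avoids retro-aldol cleavage, returns the route at 8.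

Further compounds
F1 | step 17 | (1S,4R,5S,6S,9S,10S)-10α-hydroxy-4β,9β-bis(methoxymethoxy)dauc-8(14)-en-6α-yl 3-methylbutanoate | CC(C)CC(=O)O[C@H]1CC(=C)[C@H](OCOC)[C@@H](O)[C@@]2(C)CC[C@@](OCOC)(C(C)C)[C@H]12
F2 | step 17 | (1S,4R,5S,6S,9S,10S)-4β,9β,10α-trihydroxydauc-8(14)-en-6α-yl 3-methylbutanoate | CC(C)CC(=O)O[C@H]1CC(=C)[C@H](O)[C@@H](O)[C@@]2(C)CC[C@@](O)(C(C)C)[C@H]12
F3 | step 17 | (1S,4R,5S,6S,10S)-4β,10α-dihydroxy-9-oxodauc-8(14)-en-6α-yl 3-methylbutanoate | CC(C)CC(=O)O[C@H]1CC(=C)C(=O)[C@@H](O)[C@@]2(C)CC[C@@](O)(C(C)C)[C@H]12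
F4 | step 13 | trimethylsilyl ether of 17 at the C6 hydroxyl | CC(C)(C)[Si](C)(C)OC[C@@]1(C)CC[C@@](OCOC)(C(C)C)[C@@H]1[C@@H](O[Si](C)(C)C)CC(=C)COCOC
F5 | step 13 | C9-lithio derivative of F4 (α-(methoxymethoxy)allyllithium) | CC(C)(C)[Si](C)(C)OC[C@@]1(C)CC[C@@](OCOC)(C(C)C)[C@@H]1[C@@H](O[Si](C)(C)C)CC(=C)C([Li])OCOC
F6 | step 13 | trimethylsilyl ether of 19 at the C6 hydroxyl | CC(C)(C)[Si](C)(C)OC[C@@]1(C)CC[C@@](OCOC)(C(C)C)[C@@H]1[C@@H](O[Si](C)(C)C)C/C(C[Sn](CCCC)(CCCC)CCCC)=C/OCOC
F7 | step 4 | (2S,3S)-3-({[tert-butyl(dimethyl)silyl]oxy}methyl)-2-(hydroxymethyl)-3-methylcyclopentan-1-one | CC(C)(C)[Si](C)(C)OC[C@@]1(C)CCC(=O)[C@@H]1CO
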